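The numbers in the tables stem from a simulated flask with made-up constants; noise was put on by code.

Between 15 min and 25 min the larch flask gains 2.79 mM of Prd, less than the 8.14 mM of the 10.0 min before, and you have to judge how much of the curve is still to come.

| flask | Sub | Rgt | time |
|---|---|---|---|
| larch | 50.0 mM | 40.0 mM |  |
| birch | 50.0 mM | 60.0 mM |  |
| maple | 75.0 mM | 40.0 mM |  |
| ash | 50.0 mM | 40.0 mM | 60 min |

| run | time / min | [Prd] / mM |
|---|---|---|
| larch run | 5.0 | 8.48 |
| larch run | 10 | 13.36 |
| larch run | 15 | 16.62 |
| larch run | 20 | 18.19 |
| larch run | 25 | 19.41 |
| larch run | 30 | 19.78 |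
| birch run | 5.0 | 14.55 |
| birch run | 10 | 22.05 |
| birch run | 15 | 25.64 |
| birch run | 20 | 27.30 |
| birch run | 25 | 28.32 |
| birch run | 30 | 28.39 |
| maple run | 5.0 | 10.83 |
| maple run | 10 | 16.55 |
| maple run | 15 | 20.47 |
| maple run | 20 | 22.56 |
| maple run | 25 | 24.21 |
| maple run | 30 | 25.12 |

(readings scatter by 0.2 mM)

- the power of [Rgt] that the first rate follows, about the charge of the larch run; measure it at two percent of Sub made into Prd
- the power of [Sub] that the first rate follows, about the charge of the larch run; measure it at two percent of Sub made into Prd (one fixed amount of Prd, the same in the runs compared)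
- Prd in the ash run at 60 min, as a share of the Sub charged

- Overall: Sub + Rgt -> Prd.
- Constant volume, constant temperature.
- Bound and free are read together.
- "The second partner" is Rgt.
- An order is taken over about fifteen percent of the charge, up and down.

- At 30 min the larch flask still holds c_Rgt = 20.2 mM by subtraction, so its curve flattens with Rgt, the limiting reagent by charge, not used up.
- Ash repeats the larch charge, so I carry the larch curve forward with the stall lifetime, the time in which the gain still to come shrinks by a factor e, read as the length of two equal successive intervals over the logarithm of the ratio of their gains: 9.34 min. Summing the shrinking gains leaves a tail of 1.45 mM after 25 min.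
- You need the lifetime only roughly, since 60 min lies 3.75 lifetimes past that reading: doubling it leaves 0.223 mM unmade instead of 0.0343 mM, a shift of 0.378% of the charge.
- You need the 25 min reading well, because one scatter on it moves the outcome by 0.481 mM, more than the 0.0565 mM from one scatter on the 5.0 min reading.
- So I reckon 20.8 mM, which is 41.7% of the Sub charged.
- The forecast gives 41.5% (39% to 45%), close to my figure, with the power of c_Rgt at 1.4 (1.1 to 1.75) and the power of c_Sub at 0.65 (0.4 to 0.95), and it says: “All runs stall with much Sub and Rgt left, far faster than depletion explains.”

The ash flask gives 41.3% of the Sub charged at 60 min, and about the larch charge the power of c_Rgt is 1.6 and the power of c_Sub is 0.62.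

    Sub + Rgt → Prd (1.740 M⁻¹ min⁻¹)
    Sub + 2 Rgt → Prd + Rgt (46.44 M⁻² min⁻¹)
    2 Sub ⇌ Sub2, settled at all times (63.10 M⁻¹)
    Sub → Q (0.1224 min⁻¹)

A fit in which two substrates go astray together has a root mean square residual of 3.4 scatters and forecasts 48.4% for the ash flask, above the forecast's upper end, so an ash flask at that value would have made the forecast wrong. The ash value stands 1.26 mM above the larch reading at 25 min, against the reckoned tail of 1.45 mM. In birch the same reckoning on the readings gives a stall lifetime of 7.04 min and a tail of 0.854 mM, which puts half of the charged Sub as Prd at 13.8 min, and the birch flask gets there at 14.2 min.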